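The vessel is a stirred flask of two phases: substrate and spent carrier sit in the first and salt in the second. On the list of suspects, spent carrier takes up salt to become fresh carrier, and fresh carrier turns substrate into product and returns as spent carrier.

| setting | autumn | dusk | Saturday's | Monday's |
|---|---|---|---|---|
| substrate | 0.10 M | 0.10 M | 0.10 M | 0.10 M |
| salt in the second phase | 0.105 M | 0.105 M | 0.105 M | 0.105 M |
| spent carrier | 12 mM | 35 mM | 40 mM | 20 mM |
| temperature | −45 °C | −30 °C |  |  |
| remark | run made earlier | run made earlier | at −40 °C throughout | at −20 °C until 1.0 min, from then on at −40 °C |
| time |  |  | 2.0 min | 2.0 min |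
| volume of the second phase over the first |  |  | 1.0 | 1.0 |

autumn run (percent of the substrate charged): time / min: product / % = 0.500: 0; 1.00: 1.4; 2.50: 1.8; 3.00: 3.2

dusk run (percent of the substrate charged): time / s: product / % = 15.0: 3.0; 20.0: 3.9; 40.0: 8.0; 90.0: 18.8

(scatter of a reading: 0.5 percentage points)

1. the winner by amount of product, in percent of the substrate charged; "neither" if no more than 2 percentage points parts them (Saturday's / Monday's / neither)
2. how much product is there at the end, in percent of the substrate charged: Saturday's
3. how much product is there at the end, in percent of the substrate charged: Monday's

We look for the concentration that sets the order of the rate. Let κ be the product made per carrier per minute. In the dusk run κ reads 0.343 min⁻¹ at the first reading and 0.358 min⁻¹ at the last, where product stands at 18.8% of the substrate charged, so these readings show no fall of the rate with substrate. We therefore take the uptake of salt by spent carrier as the rate-limiting step, first order in spent carrier. That order is assumed, because the two runs change carrier and temperature together. Lines through the origin give: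

κ(autumn) = 0.0783 min⁻¹, κ(dusk) = 0.354 min⁻¹

With ln κ straight in temperature, which at −20 °C reaches beyond both runs:

κ(−40 °C) = 0.130 min⁻¹, κ(−20 °C) = 0.970 min⁻¹

Let Φ be the sum of κ times time, multiplied by spent carrier over substrate:

Φ(Saturday's) = 10.4%, Φ(Monday's) = 22.0%

So Φ, a number without units, is our estimate of the product as a share of the substrate charged. Monday's has half the carrier of Saturday's, but its warm κ is 7.46 times the cold one, so by this reckoning Monday's leads by 12 percentage points. Is one number enough? Monday's Φ stands for 20.9% of the salt charged, and the last dusk reading for 17.9% with no bend in the line, so we keep the straight line.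

The forecast says Monday's, with 10.5% for Saturday's and 19.5% for Monday's, on the ground that “regeneration of the carrier is rate-limiting”, and our Monday's figure stands above it.

The flask gives 9.49% for Saturday's and 22.3% for Monday's, so the winner is Monday's.

    spent carrier + salt in the second phase ⇌ fresh carrier + spent salt in the second phase (K = 0.290, k = 0.190 M⁻¹ s⁻¹, Ea = 53.0 kJ mol⁻¹, ΔH = −62.0 kJ mol⁻¹)
    substrate + fresh carrier → product + spent carrier (k = 6.70 M⁻¹ s⁻¹, Ea = 43.0 kJ mol⁻¹)
    substrate + product ⇌ idle adduct, settled at all times (K = 2.50 M⁻¹, ΔH = −29.0 kJ mol⁻¹)
    (constants at −20 °C)

The neighbouring flask is Monday's with 0.40 M of substrate. Φ with the new charge of substrate in its denominator gives 5.50%, and that flask gives 5.83%. That neighbouring flask keeps 78% of its salt at 2.00 min, against 78% in Monday's.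

(All runs were computed for an exercise; scatter was added.)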